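## Retrosynthetic overview

1. Avoided: bringing the stereocentre in from (S)-2-methylbutanol and extending the chain away from it. Here the stereocentre itself is the reacting carbon.
2. Key disconnection, C19–C20 (the bond to the stereocentre): Cu-catalysed SN2 alkylation of (R)-2-butyl tosylate by undec-10-enylmagnesium bromide with Walden inversion, giving a C15 alkene.
3. C8–C9: hydroboration of that alkene with 9-BBN, then alkyl–alkyl Suzuki coupling with unprotected 8-bromooctan-1-ol, giving the C23 alcohol.
4. O–C1 (alkyl–O, not acyl–O): Mitsunobu coupling with unprotected 2,3-dihydroxybenzoic acid. The catechol enters last because it would destroy Grignard reagents and alkylboranes.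
5. Rings: none are formed, since the arene is bought intact. There are no protecting groups and no redox adjustments.

Assumption: the SMILES has 19 CH2 groups between the ester oxygen and the stereocentre, and [C@H] reads as S, so the target is (S)-20-methyldocosyl 2,3-dihydroxybenzoate, C30H52O4.

## Route

**Step 1**
Reactants: 1, (R)-butan-2-ol (≥99% ee)
Product: 2, (R)-butan-2-yl 4-methylbenzenesulfonate
Conditions: TsCl (1.2 equiv), pyridine, CH2Cl2, 0 → 4 °C, 16 h
Reagents that add atoms: p-toluenesulfonyl chloride, Cc1ccc(cc1)S(=O)(=O)Cl
Why: O-sulfonylation leaves the C–O bond intact, so the (R) configuration is retained, and a sulfonate (unlike a secondary bromide or iodide) reacts with cuprates by a polar SN2 path rather than a radical one.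

**Step 2**
Reactants: 3, 11-bromoundec-1-ene
Product: 4, undec-10-en-1-ylmagnesium bromide (about 0.8 M in THF, titrated and used directly)
Conditions: Mg turnings (1.2 equiv, I2-activated), THF, slow addition of 3, rt → 40 °C, 2 h
Reagents that add atoms: magnesium, [Mg]
Why: Grignard formation by insertion of Mg into the primary C–Br bond; the alkene is nine CH2 groups away, so the transient radical cannot cyclise, and slow addition limits Wurtz dimer.

**Step 3 (key step)**
Reactants: 2, (R)-butan-2-yl tosylate (1.0 equiv); 4, undec-10-en-1-ylmagnesium bromide (1.6 equiv)
Product: 5, (S)-12-methyltetradec-1-ene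
Conditions: CuI (10 mol %), TMEDA (20 mol %), LiOMe (1.0 equiv), THF, 0 °C, 24 h; aq NH4Cl; Kugelrohr distillation
Reagents that add atoms: none (all atoms of 5 come from 2 and 4)
Why: This is a Cu-catalysed Kumada-type sp3–sp3 cross-coupling in which the alkylcuprate attacks the unactivated secondary tosylate from the back (SN2-type oxidative addition, then reductive elimination), so (R)-C–OTs becomes (S)-C–C by inversion, as is long established for cuprates with 2-butyl and 2-octyl tosylates. sec-Butyl is the least hindered secondary electrophile, the E2 by-product butene is volatile, and the isolated terminal alkene is inert.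

**Step 4**
Reactants: 5, (S)-12-methyltetradec-1-ene
Product: 6, 9-[(12S)-12-methyltetradecyl]-9-borabicyclo[3.3.1]nonane (THF solution, used directly)
Conditions: 9-BBN (0.5 M in THF, 1.02 equiv), 0 °C → rt, 6 h
Reagents that add atoms: 9-borabicyclo[3.3.1]nonane (9-BBN), B1C2CCCC1CCC2
Why: Anti-Markovnikov hydroboration with bulky 9-BBN places boron on the terminal carbon (>99:1); no new stereocentre forms, and the existing one, nine CH2 groups from the alkene, is untouched. Near-stoichiometric 9-BBN leaves almost no B–H to react with the free OH in the next step.

**Step 5**
Reactants: 6, B-[(S)-12-methyltetradecyl]-9-BBN (1.2 equiv); 7, 8-bromooctan-1-ol (1.0 equiv)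
Product: 8, (S)-20-methyldocosan-1-ol
Conditions: Pd(OAc)2 (4 mol %), PCy3 (8 mol %), K3PO4·H2O (1.5 equiv), THF, rt, 24 h; NaOH/H2O2 work-up; recrystallise from acetone
Reagents that add atoms: none (all atoms of 8 come from 6 and 7; the 9-BBN cage leaves as cyclooctane-1,5-diol)
Why: In this B-alkyl (alkyl–alkyl) Suzuki–Miyaura coupling the electron-rich, bulky Pd/PCy3 catalyst adds oxidatively to the primary bromide and reductively eliminates faster than β-hydride elimination. The medium already contains water, and related couplings run in alcohol solvents, so a free primary OH should be tolerated. The stereocentre is separated from boron by eleven CH2 groups. C14 + C8 gives the C22 main chain with 19 CH2 groups.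

**Step 6**
Reactants: 8, (S)-20-methyldocosan-1-ol; 9, 2,3-dihydroxybenzoic acid
Product: 10, gentiside B
Conditions: 9 (1.3 equiv), PPh3 (1.25 equiv), DIAD (1.25 equiv, added dropwise), THF, 0 °C → rt, 12 h
Reagents that add atoms: none (the elements of water leave as Ph3P=O and reduced DIAD)
Why: Mitsunobu esterification activates the alcohol rather than the acid, so the hydroxy acid cannot self-acylate. Only the carboxylic acid (pKa about 3, versus about 10 for the phenols) is deprotonated by the betaine, giving chemoselective O-alkylation of the carboxylate at the non-stereogenic C1 under neutral conditions that spare the catechol and the remote stereocentre.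

## Compound list

1 | (R)-butan-2-ol | CC[C@@H](C)O | starting material
2 | (R)-butan-2-yl 4-methylbenzenesulfonate | CC[C@@H](C)OS(=O)(=O)c1ccc(C)cc1 | intermediate
3 | 11-bromoundec-1-ene | C=CCCCCCCCCCBr | starting material
4 | undec-10-en-1-ylmagnesium bromide | C=CCCCCCCCCC[Mg]Br | intermediate
5 | (S)-12-methyltetradec-1-ene | CC[C@H](C)CCCCCCCCCC=C | intermediate
6 | 9-[(12S)-12-methyltetradecyl]-9-borabicyclo[3.3.1]nonane | CC[C@H](C)CCCCCCCCCCCB1C2CCCC1CCC2 | intermediate
7 | 8-bromooctan-1-ol | OCCCCCCCCBr | starting material
8 | (S)-20-methyldocosan-1-ol | CC[C@H](C)CCCCCCCCCCCCCCCCCCCO | intermediate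
9 | 2,3-dihydroxybenzoic acid | OC(=O)c1cccc(O)c1O | starting material
10 | gentiside B, (S)-20-methyldocosyl 2,3-dihydroxybenzoate | CC[C@H](C)CCCCCCCCCCCCCCCCCCCOC(=O)c1cccc(O)c1O | target

## Step count

- **Total steps:** 6. Compounds 4 and 6 are carried forward in solution, so only 2, 5, 8 and 10 are isolated. No protecting groups are used.
- **Longest linear sequence:** 5 (1 → 2 → 5 → 6 → 8 → 10, or equally 3 → 4 → 5 → 6 → 8 → 10).

## Steps most likely to fail

**1. Step 3, stereoinvertive coupling.**
- Risks: E2 elimination lowers the yield. Br⁻/OTs exchange followed by a second displacement would erode the ee. The er should be checked on 8 by derivatisation with a chiral fluorescent reagent for remote stereocentres and low-temperature HPLC.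
- Fallback: set the stereocentre by catalysis on an achiral alkene.
  - Couple 4 (2.2 equiv, the first equivalent deprotonating the OH) with 10-bromodecan-1-ol (cat. Li2CuCl4, THF) to give henicos-20-en-1-ol.
  - Carry out Zr-catalysed asymmetric ethylalumination (excess Et3Al, (+)-(NMI)2ZrCl2, CH2Cl2). The facial sense is assigned by analogy with methylalumination and should be confirmed on the product.
  - Protonolysis then gives 8 directly. The expected ee is about 90–95%, and Steps 1 and 3–5 are no longer needed.

**2. Step 5, alkyl–alkyl Suzuki coupling with a free OH.**
- Risks: β-hydride elimination, protodeboronation, or interference from the hydroxyl group.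
- Fallback: olefin cross-metathesis of 5 with dec-9-enyl acetate (Hoveyda–Grubbs II, with 1,4-benzoquinone to suppress isomerisation), then H2/Pd–C and K2CO3/MeOH to give 8. The carbon count is 13 + 9 = 22. This replaces Steps 4 and 5.

**3. Step 6, unprotected Mitsunobu.**
- Risks: phenol O-alkylation, or sequestration of PPh3/DIAD by the catechol as a benzodioxaphosphorane.
- Fallback: switch to acyl activation with a masked catechol. Couple 8 with 2,3-bis(benzyloxy)benzoic acid (EDC·HCl, DMAP), then hydrogenolyse (H2, Pd/C) to give 10.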